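1. The dihydrofuran carbons C3–C2 and the side chain C1′(OH)(CH3)–C2′…C6′ are the intact skeleton of (S)-linalool: C3=C2 is its vinyl group and C1′ its carbinol stereocentre.
2. Key disconnection C3a–C3: Pt(dba)3/chiral phosphonite 1,2-diboration of that vinyl group sets C2, Suzuki–Miyaura coupling of the primary C–B bond with aryl bromide 5 makes C3a–C3, and oxidation turns C2–B into C2–OH, all in one flask.
3. Dihydrofuran ring (formed second, after the purchased benzene ring): O1–C2 by an inverting intramolecular Mitsunobu etherification; one acetal on the oxygen para to the ketone decides which phenol closes.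
4. Six-membered ring C3a–C7a (formed last): the flat acylphloroglucinol ring of 12 is dearomatised by a double C-prenylation with Pd2(dba)3/chiral bisphosphine, which sets the quaternary centres C5 and C7.
5. Arene 5 comes from 2-methylphloroglucinol by C-acylation, acetal protection of the para oxygen and bromination.

Key step: step 5

Assumption: (S)-(+)-linalool of high enantiomeric purity is taken as purchasable, and for the two ligand-controlled steps (5 and 8) the ligand antipode that gives the stated configuration is fixed in a first small run.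

Step 1
Reactants: 1 2-methylbenzene-1,3,5-triol (2-methylphloroglucinol); 2 2-methylpropanoyl chloride (isobutyryl chloride)
Product: 3 2-methyl-1-(2,4,6-trihydroxy-3-methylphenyl)propan-1-one
Conditions: AlCl3, PhNO2, 60 °C; aq. HCl work-up
Reagents that add atoms: none
Why: Friedel–Crafts C-acylation of the symmetric triol, whose two free ring carbons are equivalent, so that a single mono-ketone should form; no stereocentre.

Step 2
Reactants: 3
Product: 4 1-[2,6-dihydroxy-4-(methoxymethoxy)-3-methylphenyl]-2-methylpropan-1-one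
Conditions: MOMCl (1.05 equiv), iPr2NEt, CH2Cl2, 0 °C
Reagents that add atoms: chloromethyl methyl ether, COCCl
Why: Williamson-type acetal formation at the most acidic hydroxyl, the one para to the ketone, which unlike the two ortho hydroxyls is neither chelated to the carbonyl oxygen nor shielded by the isopropyl ketone; this one blocking group later leaves only the phenol next to the ketone able to close the furan.

Step 3
Reactants: 4
Product: 5 1-[3-bromo-2,6-dihydroxy-4-(methoxymethoxy)-5-methylphenyl]-2-methylpropan-1-one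
Conditions: NBS (1.0 equiv), MeCN, 0 °C
Reagents that add atoms: N-bromosuccinimide, O=C1CCC(=O)N1Br
Why: Electrophilic aromatic bromination at the only unsubstituted ring carbon, which is activated by three oxygen substituents; no stereocentre.

Step 4
Reactants: 6 (S)-linalool, (3S)-3,7-dimethylocta-1,6-dien-3-ol
Product: 7 triethyl{[(3S)-3,7-dimethylocta-1,6-dien-3-yl]oxy}silane
Conditions: TESOTf, 2,6-lutidine, CH2Cl2, −78 to 0 °C
Reagents that add atoms: triethylsilyl trifluoromethanesulfonate, CC[Si](CC)(CC)OS(=O)(=O)C(F)(F)F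
Why: Silylation of the tertiary alcohol with the silyl triflate keeps the allylic hydroxyl out of the metal-catalysed steps and later rules out epoxide formation during ring closure; the stereocentre is not touched.

Step 5
Reactants: 7; 5
Product: 10 1-{2,6-dihydroxy-3-[(2R,3S)-2-hydroxy-3,7-dimethyl-3-[(triethylsilyl)oxy]oct-6-en-1-yl]-4-(methoxymethoxy)-5-methylphenyl}-2-methylpropan-1-one, via bis(boronate) 8 (not isolated), via secondary boronate 9 (not isolated)
Conditions: Pt(dba)3 (1 mol %), (R,R)-TADDOL-derived aryl phosphonite (1.2 mol %), B2pin2, THF, 60 °C; then 5, Pd(OAc)2 (2 mol %), RuPhos, KOH, THF/H2O, 70 °C; then 30% H2O2, NaH2PO4 buffer, 0 °C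
Reagents that add atoms: bis(pinacolato)diboron, CC1(C)OB(OC1(C)C)B1OC(C)(C)C(C)(C)O1; hydrogen peroxide, OO
Why: Zerovalent platinum from Pt(dba)3 adds the B–B bond, the monosubstituted alkene inserts and reductive elimination gives the syn-1,2-bis(boronate) 8, while the trisubstituted C5′=C6′ alkene is too hindered to insert; the face of the vinyl group, and so C2 (R), is chosen by the phosphonite ligand, which is needed because the neighbouring C1′ centre with its alike methyl and methylene arms gives no reliable substrate bias. In the same flask Pd(OAc)2/RuPhos couples only the primary C–B bond with bromide 5 (Suzuki–Miyaura; the hindered secondary boronate stays and activates its neighbour) to form C3a–C3 in 9, and buffered peroxide converts C2–B into C2–OH with retention. The closest known reaction type is the enantioselective diboration/cross-coupling/oxidation cascade of terminal alkenes with aryl bromides. No ring is closed here; the new stereocentre C2 is under catalyst control and C1′ is carried over unchanged from linalool. The step needs alkene selectivity (terminal over trisubstituted, secured by the sterics of insertion), boron selectivity (primary over secondary, secured by the sterics of transmetalation) and survival of the aryl ketone, which as a chelated, hindered vinylogous acid should resist Dakin-type cleavage during the short, cold peroxide treatment.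

Step 6
Reactants: 10
Product: 11 1-[(2S)-6-hydroxy-4-(methoxymethoxy)-5-methyl-2-{(2S)-6-methyl-2-[(triethylsilyl)oxy]hept-5-en-2-yl}-2,3-dihydro-1-benzofuran-7-yl]-2-methylpropan-1-one
Conditions: PPh3, DIAD, toluene, 0 to 60 °C
Reagents that add atoms: none
Why: Intramolecular Mitsunobu etherification, 5-exo-tet: only the phenol next to the ketone can reach C2 (the para oxygen is an acetal, the tertiary oxygen a silyl ether), and SN2 displacement of the oxyphosphonium group inverts C2 from R to S, the ring closure compensating for the hindered, neopentyl-type carbinol.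

Step 7
Reactants: 11
Product: 12 1-{(2S)-4,6-dihydroxy-2-[(2S)-2-hydroxy-6-methylhept-5-en-2-yl]-5-methyl-2,3-dihydro-1-benzofuran-7-yl}-2-methylpropan-1-one
Conditions: conc. HCl (cat.), MeOH, 0 °C to rt
Reagents that add atoms: none
Why: Acid-catalysed transacetalisation and silyl ether methanolysis free the para phenol and the tertiary alcohol; dilute acid at or below room temperature should spare the trisubstituted alkene and the non-allylic tertiary carbinol, and no stereocentre is affected.

Step 8
Reactants: 12; 13 3-methylbut-2-en-1-yl acetate (prenyl acetate)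
Product: 15 (2S,5S,7S)-2-[(2S)-2-hydroxy-6-methylhept-5-en-2-yl]-5-methyl-5,7-bis(3-methylbut-2-en-1-yl)-7-(2-methylpropanoyl)-2,3-dihydro-1-benzofuran-4,6(5H,7H)-dione, via C5-prenyl dienone 14 (not isolated)
Conditions: Pd2(dba)3·CHCl3 (2.5 mol %), DACH-phenyl bisphosphine ligand N,N′-(trans-cyclohexane-1,2-diyl)bis[2-(diphenylphosphanyl)benzamide] (7.5 mol %, enantiomer giving 15 via 14), Cs2CO3, 13 (2.3 equiv), toluene/CH2Cl2, 0 to 40 °C
Reagents that add atoms: none
Why: Proposed new method: two Tsuji–Trost allylations with dearomatisation in one flask — zerovalent palladium ionises 13 to the π-prenyl complex, the phenoxide of 12 attacks its unsubstituted terminus through C5 (the carbon between the two free oxygens) to give 14, and the enolised triketone 14 then reacts through C7; the face at C5 is chosen by the chiral ligand pocket alone (C2 and C1′ are too remote), and at C7 the same ligand should be matched with the substrate, because C5 and C7 are related by a pseudo-twofold axis through C6 and C3a (one ligand antipode therefore places the two prenyl groups trans) and the incoming group also prefers the face anti to the C5 prenyl group; O-prenylation is reversible under these conditions and should drain to the C-alkylated products; the closest known reaction types are the intermolecular asymmetric allylic dearomatisation of naphthols with the same ligand class and the racemic dearomative C-allylation of acylphloroglucinols with zerovalent palladium.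

Compound list
1 | 2-methylbenzene-1,3,5-triol (2-methylphloroglucinol) | Cc1c(O)cc(O)cc1O | starting material
2 | 2-methylpropanoyl chloride | CC(C)C(=O)Cl | starting material
3 | 2-methyl-1-(2,4,6-trihydroxy-3-methylphenyl)propan-1-one | CC(C)C(=O)c1c(O)cc(O)c(C)c1O | intermediate
4 | 1-[2,6-dihydroxy-4-(methoxymethoxy)-3-methylphenyl]-2-methylpropan-1-one | CC(C)C(=O)c1c(O)cc(OCOC)c(C)c1O | intermediate
5 | 1-[3-bromo-2,6-dihydroxy-4-(methoxymethoxy)-5-methylphenyl]-2-methylpropan-1-one | CC(C)C(=O)c1c(O)c(Br)c(OCOC)c(C)c1O | intermediate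
6 | (3S)-3,7-dimethylocta-1,6-dien-3-ol, (S)-linalool | CC(C)=CCC[C@](C)(O)C=C | starting material
7 | triethyl{[(3S)-3,7-dimethylocta-1,6-dien-3-yl]oxy}silane | CC(C)=CCC[C@](C)(O[Si](CC)(CC)CC)C=C | intermediate
8 | triethyl{[(2R,3S)-3,7-dimethyl-1,2-bis(4,4,5,5-tetramethyl-1,3,2-dioxaborolan-2-yl)oct-6-en-3-yl]oxy}silane | CC(C)=CCC[C@](C)(O[Si](CC)(CC)CC)[C@H](B1OC(C)(C)C(C)(C)O1)CB1OC(C)(C)C(C)(C)O1 | intermediate (not isolated)
9 | 1-{3-[(2R,3S)-3,7-dimethyl-2-(4,4,5,5-tetramethyl-1,3,2-dioxaborolan-2-yl)-3-[(triethylsilyl)oxy]oct-6-en-1-yl]-2,6-dihydroxy-4-(methoxymethoxy)-5-methylphenyl}-2-methylpropan-1-one | CC(C)=CCC[C@](C)(O[Si](CC)(CC)CC)[C@H](B1OC(C)(C)C(C)(C)O1)Cc1c(O)c(C(=O)C(C)C)c(O)c(C)c1OCOC | intermediate (not isolated)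
10 | 1-{2,6-dihydroxy-3-[(2R,3S)-2-hydroxy-3,7-dimethyl-3-[(triethylsilyl)oxy]oct-6-en-1-yl]-4-(methoxymethoxy)-5-methylphenyl}-2-methylpropan-1-one | CC(C)=CCC[C@](C)(O[Si](CC)(CC)CC)[C@H](O)Cc1c(O)c(C(=O)C(C)C)c(O)c(C)c1OCOC | intermediate
11 | 1-[(2S)-6-hydroxy-4-(methoxymethoxy)-5-methyl-2-{(2S)-6-methyl-2-[(triethylsilyl)oxy]hept-5-en-2-yl}-2,3-dihydro-1-benzofuran-7-yl]-2-methylpropan-1-one | CC(C)=CCC[C@](C)(O[Si](CC)(CC)CC)[C@@H]1Cc2c(O1)c(C(=O)C(C)C)c(O)c(C)c2OCOC | intermediate
12 | 1-{(2S)-4,6-dihydroxy-2-[(2S)-2-hydroxy-6-methylhept-5-en-2-yl]-5-methyl-2,3-dihydro-1-benzofuran-7-yl}-2-methylpropan-1-one | CC(C)=CCC[C@](C)(O)[C@@H]1Cc2c(O1)c(C(=O)C(C)C)c(O)c(C)c2O | intermediate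
13 | 3-methylbut-2-en-1-yl acetate (prenyl acetate) | CC(C)=CCOC(C)=O | starting material
14 | (2S,5R)-6-hydroxy-2-[(2S)-2-hydroxy-6-methylhept-5-en-2-yl]-5-methyl-5-(3-methylbut-2-en-1-yl)-7-(2-methylpropanoyl)-2,3-dihydro-1-benzofuran-4(5H)-one (5R by the priority rules for this tautomer; same spatial arrangement at C5 as in 15) | CC(C)=CCC[C@](C)(O)[C@@H]1CC2=C(O1)C(C(=O)C(C)C)=C(O)[C@@](C)(CC=C(C)C)C2=O | intermediate (not isolated)
15 | (2S,5S,7S)-2-[(2S)-2-hydroxy-6-methylhept-5-en-2-yl]-5-methyl-5,7-bis(3-methylbut-2-en-1-yl)-7-(2-methylpropanoyl)-2,3-dihydro-1-benzofuran-4,6(5H,7H)-dione | CC(C)=CCC[C@](C)(O)[C@@H]1CC2=C(O1)[C@@](CC=C(C)C)(C(=O)C(C)C)C(=O)[C@@](C)(CC=C(C)C)C2=O | target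

Total step count: 8. Longest linear sequence: 7 steps (1 → 3 → 4 → 5 → 10 → 11 → 12 → 15).

Steps most likely to fail

Step 8 (Proposed new method). Facial selection at C5 may be poor, because the existing stereocentres are too remote to help the ligand. The second alkylation may go to the ring-fusion carbon C3a or to oxygen instead of C7, and attack at the substituted prenyl terminus is possible. The fallback uses known chemistry, sets out from 12 and comes back at 15. It is the classical base-mediated alkylative dearomatisation, run as two separate operations. 12 is treated with prenyl bromide (1.1 equiv) and NaOMe in MeOH at 0 °C. C-alkylation at C5 should give 14 together with its C5 epimer, (2S,5S)-6-hydroxy-2-[(2S)-2-hydroxy-6-methylhept-5-en-2-yl]-5-methyl-5-(3-methylbut-2-en-1-yl)-7-(2-methylpropanoyl)-2,3-dihydro-1-benzofuran-4(5H)-one F1, and the two are separated by chromatography. Isolated 14 is alkylated again at C7 (prenyl bromide, NaOMe, MeOH) to give 15 next to its C7 epimer, (2S,5S,7R)-2-[(2S)-2-hydroxy-6-methylhept-5-en-2-yl]-5-methyl-5,7-bis(3-methylbut-2-en-1-yl)-7-(2-methylpropanoyl)-2,3-dihydro-1-benzofuran-4,6(5H,7H)-dione F2, which is removed by chromatography. The configuration at C5 is then secured by separation, not by a catalyst.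

Step 5. Oxidative addition and transmetalation may be slow between a phenoxide-rich, doubly ortho-substituted aryl bromide and a β-branched primary boronate, so that protodeboronation or β-hydride elimination takes over. Face selection in the diboration next to the bulky silyloxy carbon may also be incomplete. The fallback sets out from 8 (made as in step 5 but isolated) and from 4, and comes back at 10. It replaces the cross-coupling by using the arene as a carbon nucleophile. 8 is oxidised at both boron atoms (H2O2, NaOH) to (2R,3S)-3,7-dimethyl-3-[(triethylsilyl)oxy]oct-6-ene-1,2-diol F3. The primary hydroxyl is oxidised (TEMPO cat., PhI(OAc)2, CH2Cl2) to (2S,3S)-2-hydroxy-3,7-dimethyl-3-[(triethylsilyl)oxy]oct-6-enal F4. F4 is condensed with the free ring carbon of 4 and the resulting ortho-quinone methide is reduced in the same flask (L-proline cat., Hantzsch ester, CH2Cl2), which gives 10 with C2 unchanged.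

Step 6. Formation and displacement of the oxyphosphonium ion at the neopentyl-type C2 carbinol may be sluggish, and elimination towards C3 may compete with substitution. The fallback sets out from 10 and comes back at 12. It changes the electrophile from an oxyphosphonium ion to a cyclic carbonate. The silyl ether is removed (PPTS, MeOH) to give 1-{3-[(2R,3S)-2,3-dihydroxy-3,7-dimethyloct-6-en-1-yl]-2,6-dihydroxy-4-(methoxymethoxy)-5-methylphenyl}-2-methylpropan-1-one F5. The vicinal diol is tied up with 1,1′-carbonyldiimidazole as 1-[2,6-dihydroxy-4-(methoxymethoxy)-3-methyl-5-{[(4R,5S)-5-methyl-5-(4-methylpent-3-en-1-yl)-2-oxo-1,3-dioxolan-4-yl]methyl}phenyl]-2-methylpropan-1-one F6. Heating with K2CO3 in DMF lets the phenoxide next to the ketone open the carbonate at its secondary carbon (5-exo, inversion at C2, loss of carbon dioxide) to give 1-{(2S)-6-hydroxy-2-[(2S)-2-hydroxy-6-methylhept-5-en-2-yl]-4-(methoxymethoxy)-5-methyl-2,3-dihydro-1-benzofuran-7-yl}-2-methylpropan-1-one F7. The conditions of step 7 then remove the acetal and give 12.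

Further compounds
F1 | step 8 | (2S,5S)-6-hydroxy-2-[(2S)-2-hydroxy-6-methylhept-5-en-2-yl]-5-methyl-5-(3-methylbut-2-en-1-yl)-7-(2-methylpropanoyl)-2,3-dihydro-1-benzofuran-4(5H)-one | CC(C)=CCC[C@](C)(O)[C@@H]1CC2=C(O1)C(C(=O)C(C)C)=C(O)[C@](C)(CC=C(C)C)C2=O
F2 | step 8 | (2S,5S,7R)-2-[(2S)-2-hydroxy-6-methylhept-5-en-2-yl]-5-methyl-5,7-bis(3-methylbut-2-en-1-yl)-7-(2-methylpropanoyl)-2,3-dihydro-1-benzofuran-4,6(5H,7H)-dione | CC(C)=CCC[C@](C)(O)[C@@H]1CC2=C(O1)[C@](CC=C(C)C)(C(=O)C(C)C)C(=O)[C@@](C)(CC=C(C)C)C2=O
F3 | step 5 | (2R,3S)-3,7-dimethyl-3-[(triethylsilyl)oxy]oct-6-ene-1,2-diol | CC(C)=CCC[C@](C)(O[Si](CC)(CC)CC)[C@H](O)CO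
F4 | step 5 | (2S,3S)-2-hydroxy-3,7-dimethyl-3-[(triethylsilyl)oxy]oct-6-enal | CC(C)=CCC[C@](C)(O[Si](CC)(CC)CC)[C@H](O)C=O
F5 | step 6 | 1-{3-[(2R,3S)-2,3-dihydroxy-3,7-dimethyloct-6-en-1-yl]-2,6-dihydroxy-4-(methoxymethoxy)-5-methylphenyl}-2-methylpropan-1-one | CC(C)=CCC[C@](C)(O)[C@H](O)Cc1c(O)c(C(=O)C(C)C)c(O)c(C)c1OCOC
F6 | step 6 | 1-[2,6-dihydroxy-4-(methoxymethoxy)-3-methyl-5-{[(4R,5S)-5-methyl-5-(4-methylpent-3-en-1-yl)-2-oxo-1,3-dioxolan-4-yl]methyl}phenyl]-2-methylpropan-1-one | CC(C)=CCC[C@]1(C)OC(=O)O[C@@H]1Cc1c(O)c(C(=O)C(C)C)c(O)c(C)c1OCOC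
F7 | step 6 | 1-{(2S)-6-hydroxy-2-[(2S)-2-hydroxy-6-methylhept-5-en-2-yl]-4-(methoxymethoxy)-5-methyl-2,3-dihydro-1-benzofuran-7-yl}-2-methylpropan-1-one | CC(C)=CCC[C@](C)(O)[C@@H]1Cc2c(O1)c(C(=O)C(C)C)c(O)c(C)c2OCOC
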